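**Retrosynthetic overview**
- The route rests on the four-carbon chain C9–C8–C8'–C9' (the two methyl-bearing methines and their methyls), flanked by two identical benzylic bonds C7–C8 and C7'–C8' to identical 3,4-dihydroxy-5-methoxyphenyl rings A and A'. This chain is 2-butyne at a lower oxidation level.
- Last disconnections: hydrogenolysis of four O-benzyl ethers, then syn-hydrogenation of a Z tetrasubstituted alkene, which turns the cis geometry into the meso (8R,8'S) relationship.
- Key disconnection: C7–C8 and C7'–C8' together, by twofold Suzuki–Miyaura coupling of (Z)-2,3-diborylbut-2-ene with a 3,4-bis(benzyloxy)-5-methoxybenzyl bromide.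
- The diboronate comes from syn-diboration of 2-butyne; the bromide comes from 5-hydroxyvanillin by benzylation, reduction and bromination.
- No ring is formed at any stage; rings A and A' are carried in intact from 5-hydroxyvanillin.

Key step: step 5

Assumption: lignan numbering is used (aryl C1–C6, benzylic C7, methine C8, methyl C9, primed for the second half); the target SMILES encodes the (8R,8'S) meso diastereomer, and 2-butyne, bis(pinacolato)diboron and 5-hydroxyvanillin are taken as purchased.

**Step 1**
Reactants: 1 2-butyne; 2 bis(pinacolato)diboron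
Product: 3 (Z)-2,3-bis(4,4,5,5-tetramethyl-1,3,2-dioxaborolan-2-yl)but-2-ene
Conditions: Pt(PPh3)4 (3 mol%), DMF, 80 °C, sealed tube, 1 in excess
Reagents that add atoms: none
Why: Oxidative addition of the B–B bond to zerovalent platinum, syn insertion of the alkyne into a Pt–B bond and reductive elimination place both boryl groups on the same side of the new alkene (platinum-catalysed alkyne syn-diboration), which fixes the cis relationship later carried into C8 and C8'.

**Step 2**
Reactants: 4 3,4-dihydroxy-5-methoxybenzaldehyde (5-hydroxyvanillin)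
Product: 5 3,4-bis(benzyloxy)-5-methoxybenzaldehyde
Conditions: BnBr (2.4 equiv), K2CO3, DMF, 60 °C
Reagents that add atoms: benzyl bromide, BrCc1ccccc1
Why: Twofold Williamson etherification of the two acidic phenols with an unhindered benzylic electrophile should go to completion, the aldehyde and the aryl methyl ether being inert to carbonate base.

**Step 3**
Reactants: 5 3,4-bis(benzyloxy)-5-methoxybenzaldehyde
Product: 6 [3,4-bis(benzyloxy)-5-methoxyphenyl]methanol
Conditions: NaBH4, MeOH/THF, 0 °C to rt
Reagents that add atoms: none
Why: Borohydride reduction of an aromatic aldehyde gives the primary benzylic alcohol and leaves the benzyl and methyl ethers untouched.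

**Step 4**
Reactants: 6 [3,4-bis(benzyloxy)-5-methoxyphenyl]methanol
Product: 7 3,4-bis(benzyloxy)-5-methoxybenzyl bromide
Conditions: PBr3 (0.4 equiv), CH2Cl2, 0 °C; used promptly
Reagents that add atoms: phosphorus tribromide, BrP(Br)Br
Why: Activation of the primary benzylic alcohol as a phosphite ester followed by SN2 displacement by bromide gives the benzylic bromide under conditions that aryl benzyl ethers tolerate.

**Step 5**
Reactants: 3 (Z)-2,3-bis(4,4,5,5-tetramethyl-1,3,2-dioxaborolan-2-yl)but-2-ene; 7 3,4-bis(benzyloxy)-5-methoxybenzyl bromide (2.6 equiv)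
Product: 9 (Z)-1,4-bis[3,4-bis(benzyloxy)-5-methoxyphenyl]-2,3-dimethylbut-2-ene, via mono-coupled alkenylboronate 8 (not isolated)
Conditions: Pd(PPh3)4 (10 mol%), Cs2CO3 (6 equiv), 1,4-dioxane/H2O (10:1), degassed, 60 then 85 °C
Reagents that add atoms: none
Why: Zerovalent palladium inserts into the benzylic C–Br bond of 7 to give a divalent benzylpalladium bromide, the base-activated alkenylboronate transfers its vinyl group to palladium with retention of geometry, and reductive elimination forms the sp2–sp3 bond C7–C8, after which the monoboronate 8 passes through the same cycle to form C7'–C8'. The closest known reactions are the Suzuki–Miyaura coupling of alkenyl pinacolboronates with benzylic bromides and the twofold coupling of cis-1,2-diborylalkenes to tetrasubstituted alkenes. No ring is closed and no stereocentre is created; what the step must deliver is the Z alkene, whose cis arrangement of the two benzylic arms is inherited from the syn-diboration and is kept because boron-to-palladium vinyl transfer and reductive elimination are both stereoretentive. The step needs cross-coupling to outrun hydrolysis and homocoupling of 7, for which 7 is used in excess, and it needs the double bond to stay out of conjugation with the aryl rings, which is secured because the benzylpalladium intermediate has no β-hydrogen and so offers no route to a palladium hydride that could move the alkene.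

**Step 6**
Reactants: 9 (Z)-1,4-bis[3,4-bis(benzyloxy)-5-methoxyphenyl]-2,3-dimethylbut-2-ene
Product: 10 meso-(2R,3S)-1,4-bis[3,4-bis(benzyloxy)-5-methoxyphenyl]-2,3-dimethylbutane
Conditions: [Ir(cod)(PCy3)(py)]PF6 (2 × 5 mol%), H2 (1 atm), dry CH2Cl2, rt
Reagents that add atoms: none
Why: The cationic iridium dihydride formed from this precatalyst binds tetrasubstituted alkenes in non-coordinating CH2Cl2 and delivers both hydrogens to one face (homogeneous syn-hydrogenation), so the Z alkene with its two benzylic arms cis should give C8 and C8' as the (R,S) pair from either face, that is the meso butane, with no facial selectivity required.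

**Step 7**
Reactants: 10 meso-(2R,3S)-1,4-bis[3,4-bis(benzyloxy)-5-methoxyphenyl]-2,3-dimethylbutane
Product: 11 5,5'-[(2R,3S)-2,3-dimethylbutane-1,4-diyl]bis(3-methoxybenzene-1,2-diol) (meso; target)
Conditions: H2 (1 atm), 10% Pd/C, EtOAc/MeOH, rt; filtration under argon
Reagents that add atoms: none
Why: Hydrogenolysis of the four O-benzyl ethers over Pd/C should free both catechols while the aryl methyl ethers and the saturated meso core, which has no epimerisable centre under these conditions, are unaffected.

**Compound list**
1 | 2-butyne | CC#CC | starting material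
2 | bis(pinacolato)diboron | CC1(C)OB(OC1(C)C)B1OC(C)(C)C(C)(C)O1 | starting material
3 | (Z)-2,3-bis(4,4,5,5-tetramethyl-1,3,2-dioxaborolan-2-yl)but-2-ene (boryl groups cis) | C/C(B1OC(C)(C)C(C)(C)O1)=C(\C)B1OC(C)(C)C(C)(C)O1 | intermediate
4 | 3,4-dihydroxy-5-methoxybenzaldehyde (5-hydroxyvanillin) | COc1cc(C=O)cc(O)c1O | starting material
5 | 3,4-bis(benzyloxy)-5-methoxybenzaldehyde | COc1cc(C=O)cc(OCc2ccccc2)c1OCc1ccccc1 | intermediate
6 | [3,4-bis(benzyloxy)-5-methoxyphenyl]methanol | COc1cc(CO)cc(OCc2ccccc2)c1OCc1ccccc1 | intermediate
7 | 3,4-bis(benzyloxy)-5-methoxybenzyl bromide | COc1cc(CBr)cc(OCc2ccccc2)c1OCc1ccccc1 | intermediate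
8 | 2-[(2E)-4-[3,4-bis(benzyloxy)-5-methoxyphenyl]-3-methylbut-2-en-2-yl]-4,4,5,5-tetramethyl-1,3,2-dioxaborolane (benzylic arm and boron cis; formed in step 5, not isolated) | COc1cc(C/C(C)=C(C)\B2OC(C)(C)C(C)(C)O2)cc(OCc2ccccc2)c1OCc1ccccc1 | intermediate
9 | (Z)-1,4-bis[3,4-bis(benzyloxy)-5-methoxyphenyl]-2,3-dimethylbut-2-ene | COc1cc(C/C(C)=C(C)\Cc2cc(OCc3ccccc3)c(OCc3ccccc3)c(OC)c2)cc(OCc2ccccc2)c1OCc1ccccc1 | intermediate
10 | meso-(2R,3S)-1,4-bis[3,4-bis(benzyloxy)-5-methoxyphenyl]-2,3-dimethylbutane | COc1cc(C[C@@H](C)[C@@H](C)Cc2cc(OCc3ccccc3)c(OCc3ccccc3)c(OC)c2)cc(OCc2ccccc2)c1OCc1ccccc1 | intermediate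
11 | 5,5'-[(2R,3S)-2,3-dimethylbutane-1,4-diyl]bis(3-methoxybenzene-1,2-diol) (meso) | COc1cc(C[C@@H](C)[C@@H](C)Cc2cc(O)c(O)c(OC)c2)cc(O)c1O | target

**Step count**
Total: 7 steps. Longest linear sequence: 6 steps (4 → 5 → 6 → 7 → 9 → 10 → 11).

**Steps most likely to fail**

Step 5. After the first coupling the remaining boronate 8 is tetrasubstituted and hindered. Its transmetalation may then be slower than hydrolysis or homocoupling of 7 and slower than protodeboronation of 8, so the reaction may stall at the mono-coupled stage. The fallback makes the second bond with reversed polarity. It sets out from 8, which is obtained and isolated by running step 5 with one equivalent of 7 at 60 °C. Treatment of 8 with aqueous NaOH and then I2 in THF at 0 °C (base first, so that the boronate complex undergoes ipso-iododeboronation with retention) should give the alkenyl iodide 1,2-bis(benzyloxy)-5-[(2Z)-3-iodo-2-methylbut-2-en-1-yl]-3-methoxybenzene F1. Separately, zinc insertion into 7 (Zn dust, LiCl, THF, 0 °C) should give [3,4-bis(benzyloxy)-5-methoxybenzyl]zinc bromide F2. Negishi coupling of F1 with F2 (Pd(PPh3)4, THF, 50 °C) should form C7'–C8' with retention of the alkene geometry and comes back to the route at 9.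

Step 6. Reversible insertion and β-hydride elimination at iridium may move the double bond into conjugation with an aryl ring, or to the 1,1-disubstituted position, before hydrogen is added. Reduction of such an isomerised alkene is not stereospecific, so the meso purity would be eroded; coordination of the electron-rich arenes may also deactivate the cationic catalyst. The fallback enforces the cis relationship with a ring instead of alkene geometry and sets out from 5.
- Addition of EtMgBr (THF, 0 °C) should give racemic 1-[3,4-bis(benzyloxy)-5-methoxyphenyl]propan-1-ol F3, which MnO2 (CH2Cl2, rt) oxidises to 1-[3,4-bis(benzyloxy)-5-methoxyphenyl]propan-1-one F4.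
- Oxidative dimerisation of its lithium enolate (LiN(i-Pr)2, THF, −78 °C; then CuCl2, DMF) should give 1,4-bis[3,4-bis(benzyloxy)-5-methoxyphenyl]-2,3-dimethylbutane-1,4-dione F5 as a diastereomer mixture, both isomers of which are used.
- Paal–Knorr cyclodehydration (p-TsOH, toluene, reflux) should give 2,5-bis[3,4-bis(benzyloxy)-5-methoxyphenyl]-3,4-dimethylfuran F6.
- Exhaustive hydrogenation (H2, Pd/C, EtOAc/AcOH, 50 °C) should first remove the benzyl ethers to give 2,5-bis(3,4-dihydroxy-5-methoxyphenyl)-3,4-dimethylfuran F7. It should then saturate the furan from one face to all-cis-(2R,3S,4R,5S)-2,5-bis(3,4-dihydroxy-5-methoxyphenyl)-3,4-dimethyltetrahydrofuran F8. Finally it should cleave the two benzylic C–O bonds without touching C8 and C8', which comes back to the route at 11.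

Step 7. Residual iridium or phosphine may poison the palladium so that cleavage of the four benzyl ethers stops part-way, and the liberated catechols may be oxidised to ortho-quinones by air during filtration. The fallback replaces hydrogenolysis by Lewis-acid dealkylation and sets out from 10. BCl3 with pentamethylbenzene as cation scavenger in CH2Cl2 at −78 °C, quenched with MeOH, should cleave the benzyl ethers while leaving the two aryl methyl ethers, and comes back to the route at 11 after an acidic, non-oxidising work-up. The fallback makes no compound outside the list (none F0).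

**Further compounds**
F1 | step 5 | 1,2-bis(benzyloxy)-5-[(2Z)-3-iodo-2-methylbut-2-en-1-yl]-3-methoxybenzene | COc1cc(C/C(C)=C(C)\I)cc(OCc2ccccc2)c1OCc1ccccc1
F2 | step 5 | [3,4-bis(benzyloxy)-5-methoxybenzyl]zinc bromide | COc1cc(C[Zn]Br)cc(OCc2ccccc2)c1OCc1ccccc1
F3 | step 6 | 1-[3,4-bis(benzyloxy)-5-methoxyphenyl]propan-1-ol (racemic) | CCC(O)c1cc(OC)c(OCc2ccccc2)c(OCc2ccccc2)c1
F4 | step 6 | 1-[3,4-bis(benzyloxy)-5-methoxyphenyl]propan-1-one | CCC(=O)c1cc(OC)c(OCc2ccccc2)c(OCc2ccccc2)c1
F5 | step 6 | 1,4-bis[3,4-bis(benzyloxy)-5-methoxyphenyl]-2,3-dimethylbutane-1,4-dione (diastereomer mixture) | COc1cc(C(=O)C(C)C(C)C(=O)c2cc(OCc3ccccc3)c(OCc3ccccc3)c(OC)c2)cc(OCc2ccccc2)c1OCc1ccccc1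
F6 | step 6 | 2,5-bis[3,4-bis(benzyloxy)-5-methoxyphenyl]-3,4-dimethylfuran | COc1cc(-c2oc(-c3cc(OCc4ccccc4)c(OCc4ccccc4)c(OC)c3)c(C)c2C)cc(OCc2ccccc2)c1OCc1ccccc1
F7 | step 6 | 2,5-bis(3,4-dihydroxy-5-methoxyphenyl)-3,4-dimethylfuran | COc1cc(-c2oc(-c3cc(O)c(O)c(OC)c3)c(C)c2C)cc(O)c1O
F8 | step 6 | all-cis-(2R,3S,4R,5S)-2,5-bis(3,4-dihydroxy-5-methoxyphenyl)-3,4-dimethyltetrahydrofuran (meso) | COc1cc([C@H]2O[C@@H](c3cc(O)c(O)c(OC)c3)[C@@H](C)[C@H]2C)cc(O)c1O
F0 | step 7 | none | none
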